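Which way of putting G and Q into the flask leaves you the most Z after 2.5 h?

| setting | amber | red | epsilon | beta | delta | alpha | gamma |
|---|---|---|---|---|---|---|---|
| G | 49 mM | 49 mM | 49 mM (fed, over 1.5 h) | 49 mM | 49 mM (in portions, 2, over 1.5 h) | 49 mM | 49 mM |
| Q | 2 equiv | 3 equiv | 2.00 equiv | 2.00 equiv (fed, over 25 min) | 2.00 equiv | 2.00 equiv (fed, over 1.5 h) | 2.00 equiv |
| L | 0.0082 mol% | 0.0082 mol% | 0.0082 mol% | 0.0082 mol% | 0.0082 mol% | 0.0082 mol% | 0.0082 mol% |
| remark | run made earlier | run made earlier | all else is in the flask from the start; the feed brings no volume worth counting | all else is in the flask from the start; the feed brings no volume worth counting | first portion at the start, last at 1.5 h | all else is in the flask from the start; the feed brings no volume worth counting | everything together at the start |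
| time |  |  | 2.5 h | 2.5 h | 2.5 h | 2.5 h | 2.5 h |

* the flask with the highest amount of Z, in percent of the G charged ("all alike" if they lie within 1.5 percentage points) (epsilon / beta / delta / alpha / gamma / all alike)
* final Z, as a percentage of the G charged, in epsilon
* final Z, as a percentage of the G charged, in beta
* final Z, as a percentage of the G charged, in delta
* final Z, as a percentage of the G charged, in alpha
* final Z, as a percentage of the G charged, in gamma

- a species is counted by the G in it: one E or D counts as two
- steps thought possible: J -> L + Z; Q + X <-> J; 2 G -> D; G + L <-> X; 2 J <-> E

| run | time / min | Z / % |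
|---|---|---|
| amber | 8.00 | 6.3 |
| amber | 15.0 | 12.3 |
| amber | 40.0 | 29.6 |
| amber | 90.0 | 54.7 |
| red | 6.00 | 4.8 |
| red | 15.0 | 12.2 |
| red | 30.0 | 23.5 |
| red | 50.0 | 38.1 |

(readings scatter by 0.3 percentage points)

Here L is the catalyst: it takes up G to give X, X takes up Q to give J, and J releases Z and L. Two J may pair to E. Two G may also meet and give D, a way of losing G that needs neither L nor Q.

Epsilon and alpha look nearly the same, with one reagent dosed over 1.5 h: G in epsilon, Q in alpha. Start with what the runs read. At 15.0 min, amber stands at 12.3% and red at 12.2%, level despite 3 equiv of Q against 2 equiv, so over that stretch the readings show no gain from the extra Q. At red's early pace the whole charge takes 123 min; call this reading the drain time τ, the minutes the catalyst needs for the G charged if its early pace holds.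

You have 2.5 h, longer than τ, so at that pace there is time in hand. The feed of 1.5 h is shorter than τ, so in epsilon G arrives faster than that pace removes it, and the backlog I reckon for the end of the feed is 26.8%. Alpha has its whole charge of G standing from the start, with Q arriving over the same 1.5 h. D needs two G, so if that step runs, its rate goes with the square of G, and epsilon's reckoned backlog stands against the whole charge at the start of alpha. My own reckoning therefore puts epsilon first.

The forecast differs: gamma 72%, beta 70%, alpha 66%, epsilon 62%, delta 58%. Its ground: “Feeding G holds G low, so the rate stays well below plateau and late G has less time to react.”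

The flasks give epsilon 76.3%, the highest, then delta 71.4%, gamma 62.1%, beta 59.4% and alpha 53.0%.

    J → L + Z (k = 240 /min)
    Q + X ⇌ J (K = 360 /M, k = 14000 /M/min)
    2 G → D (k = 0.190 /M/min)
    G + L ⇌ X (K = 22.0 /M, k = 33000 /M/min)
    2 J ⇌ E, settled at all times (K = 2.80 × 10⁵ /M)

Take away the step from two G to D and epsilon's lead over alpha goes from 23 percentage points to −0.63 points, the largest single effect tried. Alpha ends with D at 46.0%, epsilon at 17.2%. So watch G at 1.50 h: epsilon holds 38.8% there, above the reckoned backlog of 26.8%. In delta the second half of the charge gets 60.0 min against its share of τ, 61.5 min, and at 2.50 h G still stands at 10.1%.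

All runs are simulated on assumed constants, noise included.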